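## Retrosynthetic overview
1. The pyran ring is made last. Its O4'–CMe2 bond forms when the 5'-prenyl B-ring o-quinone tautomerises to its vinyl o-quinone methide, which then closes by oxa-6π electrocyclisation.
2. The o-quinone comes from hydrolysis of its 4',4'-dimethyl monoketal. The monoketal is made by anodic methoxylative dearomatisation of 5'-prenylhesperetin, so the 4'-OMe is removed oxidatively, without Lewis acid or strong base.
3. The key C5'–C1'' bond comes from visible-light photoredox 1,6-addition of a prenyl radical to the hesperetin-derived o-quinone monoketal. Loss of MeOH then rearomatises the ring.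
4. That first monoketal comes from anodic oxidation of (2S)-hesperetin. The native 4'-OMe fixes where the ketal forms, which makes C5' the acceptor site.
5. Rings A, C and B and the C2 stereocentre are bought intact. Only the pyran ring is built, and no protecting groups are used.

Assumption 1: (2S)-hesperetin (from citrus hesperidin) is bought as the single enantiomer, and its ee is checked by chiral HPLC because some lots are partly racemised.
Assumption 2: potassium prenyltrifluoroborate is bought; if it is out of stock, commercial prenyl-Bpin plus KHF2 gives it in one extra off-line step.

Numbering: B-ring atoms are primed and prenyl carbons are double-primed.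

## Route

**Step 1**
- Reactants: 1, (2S)-hesperetin [(2S)-5,7-dihydroxy-2-(3-hydroxy-4-methoxyphenyl)chroman-4-one]
- Product: 2, (2S)-2-(4,4-dimethoxy-3-oxocyclohexa-1,5-dien-1-yl)-5,7-dihydroxychroman-4-one (B ring as a masked o-benzoquinone: C3'=O, C4'(OMe)2)
- Conditions: graphite anode / Pt cathode, undivided cell, Bu4NBF4 (0.1 M), 2,6-lutidine (2 equiv), MeOH (0.03 M), 0 °C, potential held on the first wave (ca. +0.9 V vs Ag/AgCl), 2.1 F/mol; solution used at once
- Reagents that add atoms: methanol, CO
- Why: Known anodic methoxylative phenol dearomatisation to an o-quinone monoketal: the first wave belongs to the guaiacol-type B ring, well below the acylphloroglucinol A ring, MeOH captures the methoxy-stabilised phenoxenium ion at C4', and because that cation carries no charge at C1' and only weak lutidine base is present at 0 °C, C2–H and the bought stereocentre are untouched (no new stereocentre).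

**Step 2**
- Reactants: 2, monoketal; 3, potassium trifluoro(3-methylbut-2-en-1-yl)borate
- Product: 4, (2S)-5,7-dihydroxy-2-[3-hydroxy-4-methoxy-5-(3-methylbut-2-en-1-yl)phenyl]chroman-4-one (5'-prenylhesperetin)
- Conditions: electrolysis solution of 2 diluted with MeCN (MeOH/MeCN 1:1), 3 (1.8 equiv), 4CzIPN (3 mol %), N2, 456 nm LEDs, 0–5 °C, 4 h; then AcOH (3 equiv), 20 °C, 30 min; SiO2
- Reagents that add atoms: potassium prenyltrifluoroborate, CC(C)=CC[B-](F)(F)F.[K+]
- Why: Proposed new method: visible-light radical 1,6-addition/rearomatisation on a masked o-benzoquinone, in which excited 4CzIPN (E* ≈ +1.35 V vs SCE) oxidises 3 to the nucleophilic prenyl radical, which adds through its unhindered CH2 terminus to C5', the only open acceptor terminus of the linear dienone O=C3'–C2'=C1'–C6'=C5' (C1' is substituted, and with C4' masked as a ketal the C6' Michael site of a free o-quinone is absent); 4CzIPN•– then reduces the delocalised oxy-pentadienyl radical, the resulting dienol ketal is formally the MeOH adduct of arene 4 and loses MeOH across C4'–C5' through a methoxy-stabilised arenium ion, and the released BF3 ends as K[MeOBF3], so the process is redox- and pH-neutral and leaves the A-ring phenols, the ketone and C2 alone (no new stereocentre); the closest known chemistry is photoredox Giese-type 1,6-addition of trifluoroborate-derived radicals to p-quinone methides and dienyl acceptors, and polar addition/rearomatisation of nucleophiles on o-quinone monoketals.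

**Step 3**
- Reactants: 4, 5'-prenylhesperetin
- Product: 5, (2S)-2-[4,4-dimethoxy-5-(3-methylbut-2-en-1-yl)-3-oxocyclohexa-1,5-dien-1-yl]-5,7-dihydroxychroman-4-one
- Conditions: graphite anode / Pt cathode, undivided cell, Bu4NBF4, 2,6-lutidine, MeOH, 0 °C, first-wave potential, 2.1 F/mol; cold extractive work-up (EtOAc / pH 5 citrate), crude 5 used the same day
- Reagents that add atoms: methanol, CO
- Why: The same known anodic methoxylative dearomatisation: the trisubstituted alkene (Eox well above +1.5 V) and the A ring are not touched, dienone 5 is not oxidisable at this potential so electrolysis stops cleanly, and the C5' substituent on the dienophilic C=C should suppress Diels–Alder dimerisation (no new stereocentre).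

**Step 4**
- Reactants: 5, prenylated monoketal
- Product: 6, (2S)-5,7-dihydroxy-2-[5-(3-methylbut-2-en-1-yl)-3,4-dioxocyclohexa-1,5-dien-1-yl]chroman-4-one (5'-prenyl B-ring 3',4'-o-quinone; formed in solution, followed by UV-vis, not isolated)
- Conditions: 0.1 M aq. oxalic acid / THF 1:3 (5 mM in 5), N2, dark, 0 °C, 20–30 min
- Reagents that add atoms: water, O (its oxygen becomes O4', later the pyran oxygen)
- Why: Acid-catalysed ketal hydrolysis, as used to unmask quinone monoketals: ionisation gives the methoxy-stabilised cation, water adds at C4' and the hemiketal loses the second MeOH, while at about pH 2 and 0 °C the base-catalysed prototropic shifts of the quinone are slow and the prenyl alkene and flavanone are inert, so C2 is retained (no new stereocentre).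

**Step 5**
- Reactants: 6, 5'-prenyl o-quinone
- Product: 7, (2S)-5,7-dihydroxy-2-(8-hydroxy-2,2-dimethyl-2H-chromen-6-yl)chroman-4-one (target)
- Conditions: same flask, 0.5 M phosphate buffer added to pH 6.5, N2, dark, 0 → 20 °C, 1 h; EtOAc extraction, SiO2
- Reagents that add atoms: none
- Why: Quinone-to-quinone-methide tautomerisation followed by thermal oxa-6π electrocyclisation (the prenylquinone-to-chromenol isomerisation, established for prenyl-p-quinones): phosphate acts as general base to relay a proton from the doubly activated prenyl CH2 (allylic and bis-vinylogous to C3'=O) to O3', and the resulting 3'-hydroxy-4'-oxo-5'-(3-methylbut-2-enylidene) o-quinone methide, a fleeting mechanistic species that never accumulates, closes O4'–C3'' with rearomatisation; no oxidant is present, so the oxidisable product cannot over-oxidise, and C2 is not involved (no new stereocentre).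

## Compound list
1 | (2S)-hesperetin | `COc1ccc([C@@H]2CC(=O)c3c(O)cc(O)cc3O2)cc1O` | starting material
2 | hesperetin B-ring 4',4'-dimethoxy-3'-one (masked o-benzoquinone) | `COC1(OC)C=CC([C@@H]2CC(=O)c3c(O)cc(O)cc3O2)=CC1=O` | intermediate
3 | potassium trifluoro(3-methylbut-2-en-1-yl)borate | `CC(C)=CC[B-](F)(F)F.[K+]` | starting material
4 | (2S)-5'-prenylhesperetin | `COc1c(CC=C(C)C)cc([C@@H]2CC(=O)c3c(O)cc(O)cc3O2)cc1O` | intermediate
5 | 5'-prenyl 4',4'-dimethoxy-3'-one (masked o-benzoquinone) | `COC1(OC)C(CC=C(C)C)=CC([C@@H]2CC(=O)c3c(O)cc(O)cc3O2)=CC1=O` | intermediate
6 | 5'-prenyl B-ring 3',4'-o-quinone | `CC(C)=CCC1=CC([C@@H]2CC(=O)c3c(O)cc(O)cc3O2)=CC(=O)C1=O` | intermediate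
7 | (2S)-5,7-dihydroxy-2-(8-hydroxy-2,2-dimethyl-2H-chromen-6-yl)chroman-4-one | `CC1(C)C=Cc2cc([C@@H]3CC(=O)c4c(O)cc(O)cc4O3)cc(O)c2O1` | target

## Summary
- Total steps: 5. Steps 1→2 are telescoped, and Steps 3→4→5 run on crude material with 4→5 in one flask. There are two chromatographic isolations (4 and 7) and no protecting groups.
- Longest linear sequence: 5.
- The only stereocentre, C2 (S), comes from 1. All steps run neutral to weakly acidic at or below 20 °C. The ee of 4 and 7 is checked against 1 by chiral HPLC.

### Steps most likely to fail
1. **Step 2 (the new reaction).**
   - Risks: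
     - Diels–Alder dimerisation of 2 may outrun the slow allyl-radical addition.
     - The excited catalyst may be quenched by the phenols, especially by the easily oxidised product 4.
     - 4CzIPN•– may reduce 2 directly back to 1.
     - Sensitised ring opening of the dienone to a ketene is possible.
     - Some branched (tertiary-terminus) attack may occur.
   - Fallback (known chemistry):
     - Return to 1 and silylate the three phenols (TBSOTf, 2,6-lutidine).
     - Carry out sterically controlled Ir-catalysed C–H borylation ([Ir(OMe)(cod)]2/dtbpy, B2pin2). C5'–H is the ring C–H with only one small ortho neighbour.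
     - Couple with prenyl bromide under mild Pd-catalysed Suzuki conditions, desilylate with HF·pyridine, recheck ee, and rejoin the route at 4.
2. **Step 5.**
   - Risks:
     - Quinone 6 may tautomerise through the vinylogously acidic C2–H to a p-quinone methide, which erodes ee and leads to the flavone.
     - It may also add water or an A-ring nucleophile, or dimerise, before the prenyl CH2 shift.
   - Fallback (avoids the quinone entirely):
     - Cleave the 4'-OMe of 4 by neighbouring-hydroxyl-assisted AlI3/pyridine demethylation to (2S)-5'-prenyleriodictyol.
     - Close the ring by 6-endo phenylselenoetherification of 4'-OH onto the prenyl alkene (N-(phenylseleno)phthalimide, cat. CSA, CH2Cl2, –78 → 0 °C).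
     - Finish with selenoxide syn-elimination (H2O2, 0 °C), which can only eliminate toward the benzylic CH2 and gives the 2,2-dimethylchromene.
3. **Step 1.**
   - Risks:
     - MeOH may attack at C6' (para to O3').
     - Phenoxyl radicals may dimerise.
     - Monoketal 2 may dimerise before use.
     - Monoketal 2 may lose C2–H and MeOH under base to give the flavone diosmetin.
   - Fallback: change the acceptor to the more persistent orthoquinol acetate (4'-acetoxy-4'-methoxy dienone). It is made by PhI(OAc)2 acetoxylative dearomatisation (Wessely type) in CH2Cl2/MeCN at –40 °C without amine base. It is used in Step 2, where AcOH is the leaving group on rearomatisation.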